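Ring D (C1'–C4'; locants as defined below), with its oxygens at C1' and C4' para to each other and fused to the chlorohydroquinone ring B, is treated as a furan that has added across the C4a'–C8a' bond of a ring B aryne. The precursor is a flat diaryl ether: the C8' oxygen of ring B already sits on C4 of a naphthalene, whose peri carbon C5 carries a 5-methoxyfuran-2-yl group. One operation (aryne formation, intramolecular Diels–Alder reaction, ketal opening) forms the C8a'–C1' and C4a'–C4' bonds, ring D, the quaternary C1' carbinol and a seven-membered tether ring. The C1' hydroxyl later closes the spiroketal at C4 by oxidative dearomatisation; both halves come from 4-bromo-2,5-dichlorophenol.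

Key step: step 6

Remark on numbering and stereochemistry: unprimed locants C1–C8a are the half that ends as the epoxy ketone (C1 ketone, C2/C3 epoxide, C4 spiro carbon, C5 bonded to C1', C7 Cl, C8 OH; benzene ring = ring A, C1–C4 ring = ring C). Primed locants are the other half (C1' quaternary, C2'/C3' epoxide, C4' carbinol, C5' OH, C6' Cl, C8' ether oxygen; benzene ring = ring B, C1'–C4' ring = ring D). The target SMILES is read as: C1'–O and the 2',3'-epoxide on one face of ring D, 4'-OH on the other; the 2,3-epoxide on the face of the ketal oxygen that leads to C1'. Men = (1R,2S,5R)-2-isopropyl-5-methylcyclohexyl; MenOCH2O is the formaldehyde acetal of (−)-menthol. It serves as ortho-metalation director and as a covalently bound chiral handle. The key step is not expected to be face-selective, so the single enantiomer is obtained by separating the two C1' diastereomers at the end of step 6; the unwanted (1'R) diastereomer is removed there and is not carried further.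

Step 1
Reactants: 1 4-bromo-2,5-dichlorophenol; 2 (−)-chloromethyl menthyl ether
Product: 3 1-bromo-2,5-dichloro-4-(MenOCH2O)benzene
Conditions: NaH, THF–DMF, 0 °C → rt
Reagents that add atoms: none
Why: Williamson-type O-alkylation of the sodium phenoxide by the α-chloro ether should give the mixed formaldehyde acetal that serves both halves of the target; no stereocenter is formed.

Step 2
Reactants: 3 1-bromo-2,5-dichloro-4-(MenOCH2O)benzene; 4 2-methoxyfuran
Product: 7 2-[2,5-dichloro-4-(MenOCH2O)phenyl]-5-methoxyfuran, via 5-lithio-2-methoxyfuran 5 (not isolated), via furylzinc chloride 6 (not isolated)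
Conditions: 4, n-BuLi, THF, −78 → 0 °C; ZnCl2; then 3, Pd(PPh3)4 (cat.), THF, 55 °C
Reagents that add atoms: none
Why: Negishi coupling, in which zerovalent palladium should insert only into the C–Br bond (the aryl chlorides are inert here) and the furan, lithiated at its free α-position and transmetalated to zinc, is transferred.

Step 3
Reactants: 8 furan-2(5H)-one
Product: 9 2-(triisopropylsilyloxy)furan
Conditions: i-Pr3SiOTf, Et3N, CH2Cl2, 0 °C → rt
Reagents that add atoms: triisopropylsilyl trifluoromethanesulfonate, CC(C)[Si](C(C)C)(C(C)C)OS(=O)(=O)C(F)(F)F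
Why: Soft enolisation of the butenolide and O-silylation of the dienolate should give the aromatic silyloxyfuran.

Step 4
Reactants: 7 2-[2,5-dichloro-4-(MenOCH2O)phenyl]-5-methoxyfuran; 9 2-(triisopropylsilyloxy)furan
Product: 13 6-chloro-8-(5-methoxyfuran-2-yl)-5-(MenOCH2O)-4-(triisopropylsilyloxy)naphthalen-1-ol, via aryllithium 10 (not isolated), via aryne 11 (not isolated), via oxa-bridged cycloadduct 12 (not isolated)
Conditions: n-BuLi (1.05 equiv), THF (0.02 M in 7), −78 °C; 9 (6 equiv), −78 → −20 °C; pH 7 buffer, then SiO2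
Reagents that add atoms: none
Why: Acetal-directed ortho-lithiation at the only hydrogen flanked by the acetal oxygen and chlorine, loss of LiCl and an aryne Diels–Alder reaction with the excess silyloxyfuran (the excess suppresses capture by the methoxyfuran of a second molecule), whose nucleophilic C5 should bond to the aryne carbon remote from the inductively withdrawing acetal oxygen, so that opening of the bridgehead silyl ketal and tautomerisation leave the free hydroxyl peri to the furyl group and the silyl ether peri to the acetal; no stereocenter remains.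

Step 5
Reactants: 13 the naphthol of step 4; 3 1-bromo-2,5-dichloro-4-(MenOCH2O)benzene
Product: 14 diaryl ether (naphthol oxygen of 13 bonded to C1 of the 2,5-dichloro-4-(MenOCH2O)phenyl group)
Conditions: CuI (cat.), N,N-dimethylglycine, Cs2CO3, dioxane, 100 °C, argon
Reagents that add atoms: none
Why: Ullmann diaryl ether synthesis, in which copper should activate only the C–Br bond of 3 and the amino acid ligand should allow the peri-hindered caesium naphthoxide to couple.

Step 6
Reactants: 14 diaryl ether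
Product: 18 (1'S)-quinol (1'-hydroxy-4'-oxo ring D on the seven-membered ether-bridged skeleton), via aryllithium 15 (not isolated), via aryne 16 (not isolated), via oxa-bridged cycloadduct 17 (not isolated)
Conditions: n-BuLi (1.1 equiv), THF (0.005 M), −78 → −20 °C; then 0.5 M aq. HCl, THF, 0 °C; chromatographic separation of the two C1' diastereomers
Reagents that add atoms: water, O
Why: n-BuLi should remove the ring B hydrogen between the chelating acetal oxygen and chlorine, LiCl is lost to give aryne 16 (C4a'≡C8a'), and the aryne adds across the two α-carbons of the tethered 2-aryl-5-methoxyfuran in an intramolecular Diels–Alder reaction; aqueous acid then opens the strained bridgehead methyl ketal of 17 at its C4'–O(bridge) bond, leaving the furan oxygen on C1' as a tertiary hydroxyl and C4' as the enone carbonyl. The closest known reaction type is the aryne–2-alkoxyfuran [4+2] cycloaddition followed by ring opening of the oxa-bridged adduct. Ring D closes in the concerted, asynchronous [4+2] event (bonds C8a'–C1' and C4a'–C4'), and the seven-membered oxepine ring (C4, O, C8', C8a', C1', C5, C4a) closes at the same time as the tether ring of the cycloaddition. The only new stereocenter that survives is C1'; it is set by the furan face that the aryne meets, and since nothing in the substrate distinguishes the two faces, 18 and its (1'R) epimer are expected in similar amounts and should be separable as diastereomers by virtue of the menthyl groups, only 18 being carried on. The step needs site selectivity in the metalation, secured by the acetal/chlorine pair (the diaryl ether oxygen is a much weaker director), and a single orientation of the cycloaddition, secured by the short diaryl ether tether, which lets only C8a' reach C1'.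

Step 7
Reactants: 18 (1'S)-quinol
Product: 19 (1'S,4'R)-trans-1',4'-diol
Conditions: NaBH4, CeCl3·7H2O, MeOH–CH2Cl2, −78 → −40 °C
Reagents that add atoms: none
Why: Luche reduction should give clean 1,2-reduction, with hydride expected on the carbonyl face syn to the C1' hydroxyl (the usual electrostatic preference of 4-oxygenated cyclohexadienones, reinforced by the C1' aryl group on the other face), which places the new C4' hydroxyl trans to the C1' oxygen.

Step 8
Reactants: 19 trans-diol
Product: 20 C4' tert-butyldimethylsilyl ether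
Conditions: TBSCl, imidazole, 4-(dimethylamino)pyridine (cat.), DMF, rt
Reagents that add atoms: tert-butyldimethylsilyl chloride, CC(C)(C)[Si](C)(C)Cl
Why: Silylation should discriminate the secondary allylic alcohol from the hindered tertiary one, and the bulky silyl ether then shields the lower face of ring D; no stereocenter changes.

Step 9
Reactants: 20 silyl ether
Product: 21 2',3'-epoxide (cis to the C1' hydroxyl and trans to the C4' silyl ether)
Conditions: VO(acac)2 (cat.), t-BuOOH, CH2Cl2, 0 °C → rt
Reagents that add atoms: tert-butyl hydroperoxide, CC(C)(C)OO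
Why: Vanadium-catalysed hydroxyl-directed epoxidation, in which the tertiary allylic C1' hydroxyl should deliver oxygen to the C2'=C3' bond on its own face, which is also the face away from the C4' silyl ether, setting C2' and C3'.

Step 10
Reactants: 21 epoxide
Product: 23 spiroketal enone, via free naphthol 22 (not isolated)
Conditions: TBAF (1.0 equiv), AcOH (1.0 equiv), THF, −20 °C; then PhI(OAc)2, MeCN, 0 °C
Reagents that add atoms: none
Why: Fluoride should cleave the aryl silyl ether much faster than the secondary alkyl silyl ether, and the trivalent iodine reagent then effects oxidative dearomatisation of the 4-aryloxy-1-naphthol, the C1' hydroxyl trapping C4 to close the five-membered ring (C4, O, C1', C5, C4a); the configuration at C4 is dictated by C1', because the new oxygen bridge can span only one face.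

Step 11
Reactants: 23 spiroketal enone
Product: 24 protected bis-epoxide
Conditions: t-BuOOH, 1,8-diazabicyclo[5.4.0]undec-7-ene, CH2Cl2, 0 °C → rt
Reagents that add atoms: tert-butyl hydroperoxide, CC(C)(C)OO
Why: Weitz–Scheffer epoxidation, in which tert-butyl peroxide anion should add to C3 from the face of the ketal oxygen that leads to C1', the other face being covered by ring B, and the enolate closes the epoxide, setting C2 and C3.

Step 12
Reactants: 24 protected bis-epoxide
Product: 25 target CNP0289684.3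
Conditions: CF3CO2H–H2O–CH2Cl2, 0 °C → rt
Reagents that add atoms: none
Why: Acid-catalysed hydrolysis should cleave the two formaldehyde acetals and the silyl ether in one operation, while the electron-poor epoxides and the aryl spiroketal are expected to survive the brief exposure; no stereocenter is touched.

Compound list

1 | 4-bromo-2,5-dichlorophenol | Oc1cc(Cl)c(Br)cc1Cl | starting material
2 | (−)-chloromethyl menthyl ether, (1R,2S,5R)-2-isopropyl-5-methylcyclohexyl chloromethyl ether | ClCO[C@@H]1C[C@H](C)CC[C@H]1C(C)C | starting material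
3 | 1-bromo-2,5-dichloro-4-(MenOCH2O)benzene | Brc1cc(Cl)c(OCO[C@@H]2C[C@H](C)CC[C@H]2C(C)C)cc1Cl | intermediate
4 | 2-methoxyfuran | COc1ccco1 | starting material
5 | 5-lithio-2-methoxyfuran | COc1ccc([Li])o1 | intermediate
6 | (5-methoxyfuran-2-yl)zinc chloride | COc1ccc([Zn]Cl)o1 | intermediate
7 | 2-[2,5-dichloro-4-(MenOCH2O)phenyl]-5-methoxyfuran | COc1ccc(o1)-c1cc(Cl)c(OCO[C@@H]2C[C@H](C)CC[C@H]2C(C)C)cc1Cl | intermediate
8 | furan-2(5H)-one | O=C1C=CCO1 | starting material
9 | 2-(triisopropylsilyloxy)furan | CC(C)[Si](C(C)C)(C(C)C)Oc1ccco1 | intermediate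
10 | 2-[2,5-dichloro-3-lithio-4-(MenOCH2O)phenyl]-5-methoxyfuran | COc1ccc(o1)-c1cc(Cl)c(OCO[C@@H]2C[C@H](C)CC[C@H]2C(C)C)c([Li])c1Cl | intermediate
11 | 4-chloro-6-(5-methoxyfuran-2-yl)-3-(MenOCH2O)benzyne | COc1ccc(o1)C1=CC(Cl)=C(OCO[C@@H]2C[C@H](C)CC[C@H]2C(C)C)C#C1 | intermediate
12 | 7-chloro-5-(5-methoxyfuran-2-yl)-8-(MenOCH2O)-1-(triisopropylsilyloxy)-1,4-dihydro-1,4-epoxynaphthalene (both bridgehead configurations) | CC(C)[Si](C(C)C)(C(C)C)OC12C=CC(O1)c1c(-c3ccc(OC)o3)cc(Cl)c(OCO[C@@H]3C[C@H](C)CC[C@H]3C(C)C)c12 | intermediate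
13 | 6-chloro-8-(5-methoxyfuran-2-yl)-5-(MenOCH2O)-4-(triisopropylsilyloxy)naphthalen-1-ol (target locants: 4-OH, 1-OSi, 5-furyl, 7-Cl, 8-acetal) | CC(C)[Si](C(C)C)(C(C)C)Oc1ccc(O)c2c(-c3ccc(OC)o3)cc(Cl)c(OCO[C@@H]3C[C@H](C)CC[C@H]3C(C)C)c12 | intermediate
14 | diaryl ether: 13 O-arylated by the 2,5-dichloro-4-(MenOCH2O)phenyl group (C4–O–C8') | CC(C)[Si](C(C)C)(C(C)C)Oc1ccc(Oc2cc(Cl)c(OCO[C@@H]3C[C@H](C)CC[C@H]3C(C)C)cc2Cl)c2c(-c3ccc(OC)o3)cc(Cl)c(OCO[C@@H]3C[C@H](C)CC[C@H]3C(C)C)c12 | intermediate
15 | aryllithium: 14 lithiated on ring B between the acetal oxygen and chlorine (future C4a') | CC(C)[Si](C(C)C)(C(C)C)Oc1ccc(Oc2cc(Cl)c(OCO[C@@H]3C[C@H](C)CC[C@H]3C(C)C)c([Li])c2Cl)c2c(-c3ccc(OC)o3)cc(Cl)c(OCO[C@@H]3C[C@H](C)CC[C@H]3C(C)C)c12 | intermediate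
16 | aryne: ring B of 14 with a C4a'≡C8a' triple bond | CC(C)[Si](C(C)C)(C(C)C)Oc1ccc(OC2=CC(Cl)=C(OCO[C@@H]3C[C@H](C)CC[C@H]3C(C)C)C#C2)c2c(-c3ccc(OC)o3)cc(Cl)c(OCO[C@@H]3C[C@H](C)CC[C@H]3C(C)C)c12 | intermediate
17 | oxa-bridged cycloadduct: 1',4'-epoxy-4'-methoxy-1',4'-dihydro ring D, C1' bonded to C5 (the bridgehead diastereomer that leads to 18) | CC(C)[Si](C(C)C)(C(C)C)Oc1ccc2Oc3cc(Cl)c(OCO[C@@H]4C[C@H](C)CC[C@H]4C(C)C)c4c3[C@@]5(O[C@@]4(OC)C=C5)c3cc(Cl)c(OCO[C@@H]4C[C@H](C)CC[C@H]4C(C)C)c1c23 | intermediate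
18 | (1'S)-quinol: 1'-hydroxy-4'-oxo-1',4'-dihydro ring D; ring B with 6'-Cl and 5'-OCH2OMen; C8'–O–C4 ether and C1'–C5 bond (seven-membered ring); naphthalene with 1-OSi(i-Pr)3, 7-Cl, 8-OCH2OMen | CC(C)[Si](C(C)C)(C(C)C)Oc1ccc2Oc3cc(Cl)c(OCO[C@@H]4C[C@H](C)CC[C@H]4C(C)C)c4c3[C@](O)(C=CC4=O)c3cc(Cl)c(OCO[C@@H]4C[C@H](C)CC[C@H]4C(C)C)c1c23 | intermediate
19 | (1'S,4'R)-diol: 18 with C4' reduced, 4'-OH trans to 1'-OH | CC(C)[Si](C(C)C)(C(C)C)Oc1ccc2Oc3cc(Cl)c(OCO[C@@H]4C[C@H](C)CC[C@H]4C(C)C)c4c3[C@](O)(C=C[C@H]4O)c3cc(Cl)c(OCO[C@@H]4C[C@H](C)CC[C@H]4C(C)C)c1c23 | intermediate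
20 | (1'S,4'R)-4'-O-tert-butyldimethylsilyl ether of 19 | CC(C)[Si](C(C)C)(C(C)C)Oc1ccc2Oc3cc(Cl)c(OCO[C@@H]4C[C@H](C)CC[C@H]4C(C)C)c4c3[C@](O)(C=C[C@H]4O[Si](C)(C)C(C)(C)C)c3cc(Cl)c(OCO[C@@H]4C[C@H](C)CC[C@H]4C(C)C)c1c23 | intermediate
21 | (1'S,2'R,3'S,4'S)-2',3'-epoxide of 20, epoxide cis to 1'-OH and trans to 4'-OSi | CC(C)[Si](C(C)C)(C(C)C)Oc1ccc2Oc3cc(Cl)c(OCO[C@@H]4C[C@H](C)CC[C@H]4C(C)C)c4c3[C@](O)([C@@H]5O[C@@H]5[C@H]4O[Si](C)(C)C(C)(C)C)c3cc(Cl)c(OCO[C@@H]4C[C@H](C)CC[C@H]4C(C)C)c1c23 | intermediate
22 | free C1 naphthol of 21 | Oc1ccc2Oc3cc(Cl)c(OCO[C@@H]4C[C@H](C)CC[C@H]4C(C)C)c4c3[C@](O)([C@@H]5O[C@@H]5[C@H]4O[Si](C)(C)C(C)(C)C)c3cc(Cl)c(OCO[C@@H]4C[C@H](C)CC[C@H]4C(C)C)c1c23 | intermediate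
23 | spiroketal enone (4R,1'S,2'R,3'S,4'S): C1 ketone, C2=C3, C4 ketal carbon bonded to O–C8' and O–C1'; 8- and 5'-OCH2OMen, 4'-OSi | O=C1c2c(OCO[C@@H]6C[C@H](C)CC[C@H]6C(C)C)c(Cl)cc3c2[C@@]2(Oc4cc(Cl)c(OCO[C@@H]6C[C@H](C)CC[C@H]6C(C)C)c5c4[C@]3(O2)[C@@H]2O[C@@H]2[C@H]5O[Si](C)(C)C(C)(C)C)C=C1 | intermediate
24 | protected bis-epoxide (2S,3R,4S,1'S,2'R,3'S,4'S): 23 with the 2,3-epoxide on the face of the O–C1' ketal oxygen | O=C1c2c(OCO[C@@H]6C[C@H](C)CC[C@H]6C(C)C)c(Cl)cc3c2[C@@]2(Oc4cc(Cl)c(OCO[C@@H]6C[C@H](C)CC[C@H]6C(C)C)c5c4[C@]3(O2)[C@@H]2O[C@@H]2[C@H]5O[Si](C)(C)C(C)(C)C)[C@@H]2O[C@H]12 | intermediate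
25 | CNP0289684.3 (2S,3R,4S,1'S,2'R,3'R,4'S in the locants above) | O=C1c2c(O)c(Cl)cc3c2[C@@]2(Oc4cc(Cl)c(O)c5c4[C@]3(O2)[C@@H]2O[C@@H]2[C@H]5O)[C@@H]2O[C@H]12 | target

Total step count: 12. Longest linear sequence: 11 steps (steps 1, 2, 4, 5, 6, 7, 8, 9, 10, 11, 12; step 3 is a one-step side branch).

Steps most likely to fail

Step 6 (key step). The base may remove a different ring hydrogen (above all the one between the diaryl ether oxygen and chlorine on ring B) or add to the aryne, so that the wrong aryne or none is formed. The fallback makes the same aryllithium by bromine–lithium exchange; it sets out from naphthol 13 and comes back at quinol 18. Commercial 2,5-dichlorophenol is iodinated para to the hydroxyl (N-iodosuccinimide, MeCN) to 2,5-dichloro-4-iodophenol F1, brominated at the remaining ortho position (N-bromosuccinimide, DMF) to 2-bromo-3,6-dichloro-4-iodophenol F2 and alkylated with 2 (NaH, DMF) to 2-bromo-3,6-dichloro-4-iodo-1-(MenOCH2O)benzene F3. Ullmann coupling of 13 with F3 (CuI, N,N-dimethylglycine, Cs2CO3, dioxane, 80 °C) should take place at the unhindered C–I bond and give the ring B bromide of the diaryl ether F4. n-BuLi at −100 °C should then exchange the bromine and give aryllithium 15, which on warming follows the course of step 6 through 16 and 17 to 18.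

Step 5. C–O bond formation at the peri-hindered, electron-rich naphthoxide may be slow at 100 °C, leaving time for silyl loss or oxidative degradation. The fallback is a Chan–Lam coupling at room temperature; it sets out from bromide 3 and comes back at diaryl ether 14. Bromine–magnesium exchange of 3 (i-PrMgCl·LiCl, THF, −15 °C), B(OMe)3 and aqueous work-up should give [2,5-dichloro-4-(MenOCH2O)phenyl]boronic acid F5, which is coupled with 13 (Cu(OAc)2, pyridine, 4 Å molecular sieves, CH2Cl2, air, rt) to give 14.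

Step 12. The acid needed for the acetals may open the ring C epoxy ketone. The fallback removes the acetals and the silyl ether before ring C is epoxidised; it sets out from enone 23 and comes back at target 25. CF3CO2H–H2O–CH2Cl2 at 0 °C should give the deprotected triol enone F6, and Weitz–Scheffer epoxidation in the presence of the free phenols (t-BuOOH, 1,5,7-triazabicyclo[4.4.0]dec-5-ene, CH2Cl2) should then give 25 with the facial preference of step 11.

Further compounds
F1 | step 6 | 2,5-dichloro-4-iodophenol | Oc1cc(Cl)c(I)cc1Cl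
F2 | step 6 | 2-bromo-3,6-dichloro-4-iodophenol | Oc1c(Br)c(Cl)c(I)cc1Cl
F3 | step 6 | 2-bromo-3,6-dichloro-4-iodo-1-(MenOCH2O)benzene | Clc1cc(I)c(Cl)c(Br)c1OCO[C@@H]2C[C@H](C)CC[C@H]2C(C)C
F4 | step 6 | diaryl ether 14 carrying bromine on ring B between the acetal oxygen and chlorine | CC(C)[Si](C(C)C)(C(C)C)Oc1ccc(Oc2cc(Cl)c(OCO[C@@H]3C[C@H](C)CC[C@H]3C(C)C)c(Br)c2Cl)c2c(-c3ccc(OC)o3)cc(Cl)c(OCO[C@@H]3C[C@H](C)CC[C@H]3C(C)C)c12
F5 | step 5 | [2,5-dichloro-4-(MenOCH2O)phenyl]boronic acid | OB(O)c1cc(Cl)c(OCO[C@@H]2C[C@H](C)CC[C@H]2C(C)C)cc1Cl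
F6 | step 12 | deprotected spiroketal enone (8-OH, 5'-OH, 4'-OH, 2',3'-epoxide, C2=C3) | O=C1c2c(O)c(Cl)cc3c2[C@@]2(Oc4cc(Cl)c(O)c5c4[C@]3(O2)[C@@H]2O[C@@H]2[C@H]5O)C=C1
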